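## Analysis of the target

The target is 7-hydroxy-5-methoxy-6-[(2S)-1-methylpiperidin-2-yl]flavone: ring A (C4a, C5–C8, C8a) is a 1,3,5-trioxygenated benzene fused to the 4-pyranone ring C (O1, C2–C4, C4a, C8a), and ring B is an unsubstituted phenyl on C2. Ring A carries a methoxy group on C5, the N-methylpiperidine on C6 (bonded through C2′), a free hydroxyl on C7 and hydrogen on C8. C2′ is the only stereocentre; it is (S), benzylic and α to a tertiary amine, so no relative configuration has to be controlled, but the centre must not be lost. It is also the weak point, because a benzylic amine flanked by two ortho oxygens, one of them a free phenol, can ionise toward an ortho-quinone methide, which endangers the configuration under acid, strong base or heat once the amine is free. Other sensitive groups are the reducible C2=C3 bond, the pyranone (opened by nucleophilic bases) and the 5-methoxy group peri to C4=O (cleaved by Lewis acids). The difficulty is regiochemical: C6 and C8 of a 5,7-dioxygenated flavone are both nucleophilic, so any substitution on the finished arene has to choose between them, and O5 has to be told from O7. The strategy rests on reading C5–C6–C7 as a β-keto ester unit (C5 the carboxyl carbon, C6 the α-carbon, C7 the ketone) in a chain that continues through the C8 methylene into C8a and C4a of a ready-made 6-phenyl-4-pyranone, so that C6 carries the piperidine before ring A exists and C2′ is taken from the chiral pool.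

## Retrosynthetic reasoning

**25 ⇒ 22.** The N1′–CH3 bond and the O7–H bond are cut last. In 22 the nitrogen is a benzyl carbamate and O7 a benzyl ether, so one hydrogenolysis frees amine 23, and reductive methylation in the same flask proceeds through 24. The basic amine, which makes C2′ labile, therefore appears only in the final, neutral, room-temperature operation.

**22 ⇒ 21 ⇒ 20.** The O5–CH3 and O7–benzyl bonds are cut in that order. In 20 the 5-OH is hydrogen-bonded to C4=O and the 7-OH is the more acidic, so O7 is alkylated first under mild base and O5 afterwards under more forcing conditions. No other order distinguishes the two oxygens as simply.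

**20 ⇒ 17 (key disconnection).** Ring A is opened at C4a–C5. This bond joins the nucleophilic pyranone carbon C4a to a carboxyl-level carbon C5, so the forward reaction is an acylation of C4a by acylketene 18, generated thermally from the tert-butyl β-keto ester 17; cyclohexadienone 19 then aromatises. Cutting here, and not at C6–C2′ on a finished flavone, removes the C6/C8 question, because the piperidine sits on the α-carbon of the β-keto ester and cannot end up anywhere else. The forward step must make one C–C bond and one ring without base or acid and without touching C2′.

**17 ⇒ 7 + 14.** The C6–C7 bond is cut. A direct acylation of ester enolate 13 by imidazolide 15 would be the shortest forward reaction, but the methylene of 15 lies between an activated acyl group and a vinylogous ketone and would simply protonate 13. Cutting C7–C8 instead has the mirror-image problem, since the C7 acyl donor would then carry an acidic C6–H between two carbonyl groups and would quench lithiated pyranone 6. The nucleophile is therefore made non-basic: malonic half ester 14, as its magnesium chelate, acylates through 16 and loses its carboxyl group afterwards. This costs one step and removes the acid–base conflict.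

**14 ⇒ 12 ⇒ 10 ⇒ 8.** The extra carboxyl group of 14 is removed (carboxylation of enolate 13 in the forward direction). The C6 methylene of 12 is then excised by a diazoketone homologation: 10 rearranges through ketene 11 with migration of C2′ and retention of configuration. This leads back to acid 8, which supplies the stereocentre and the ring nitrogen already protected as a thermally robust carbamate.

**7 ⇒ 5 ⇒ 4 ⇒ 1 + 2.** The carboxyl group of 7 is removed from the vinylogously acidic 2-methyl group of pyranone 5 (lateral metalation to 6 and carboxylation in the forward direction). Pyranone 5 is the cyclodehydration product of triketone 4, and 4 comes from acylation of the terminal carbon of dianion 3 of diketone 1 by ester 2.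

## Alternatives that were turned down

Alternative 1: Both bonds to the benzylic carbon that lie outside ring A, N1′–C2′ and C2′–C3′, would be cut. In the forward direction the aldehyde 6-formyl-7-hydroxy-5-methoxyflavone A2, the amine N-methylbut-3-en-1-amine A3 and vinylboronic acid A4 would be combined in a catalytic asymmetric borono-Mannich (Petasis) reaction under a chiral biaryl diol catalyst. This would give the acyclic diene amine 6-[(1S)-1-[but-3-enyl(methyl)amino]prop-2-enyl]-7-hydroxy-5-methoxyflavone A1. Ring-closing metathesis and hydrogenation of the new ring alkene would then complete the piperidine.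
- For: the plan is convergent, the N-methyl group is present from the start, the ortho-hydroxyl of A2 activates the boron reagent, and only three operations follow A2. In convergence and in relying on catalytic stereocontrol of a known class it is stronger than the chosen route.
- Against: A2 needs a C6-selective formylation of a 5,7-dioxygenated flavone, so the C6/C8 problem is only moved. Its aldehyde is flanked by two ortho oxygens, which makes enantiocontrol doubtful. The stereocentre of A1 is benzylic, allylic and ortho to a phenol, so ionisation to a quinone methide can erode it. The basic amine interferes with metathesis, and the hydrogenation has to spare C2=C3.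
- In comparison, the chosen route fixes C6 by connectivity and carries a chiral-pool stereocentre as a carbamate until the last step.

Alternative 2: The piperidine would be annulated onto a symmetric arene by cutting C2′–C3′ and N1′–C6′. In the forward direction 4-chlorobutylmagnesium bromide A7 would add to the (R)-N-tert-butanesulfinyl aldimine A6, an aryl aldimine with benzyloxy groups at both ortho positions and a triisopropylsilyloxy group para. The resulting sulfinamide anion would then displace the terminal chloride on warming with base, closing the ring to the N-sulfinyl 2-arylpiperidine A5. Ring C would be built afterwards.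
- For: the stereo-determining addition is auxiliary-controlled and well understood, and the symmetric ring makes the later acylation position unambiguous. In reliability of the individual reactions this is the strongest of the plans and stronger than the chosen key step.
- Against: the aldimine carbon of A6 sits between two ortho benzyloxy groups, which hinders addition and may chelate the reagent and change the facial preference. From A5 the flavone has to be built by acylation, acyl transfer and acid cyclodehydration on a 2,4,6-trioxygenated benzylic amine that ionises easily. O5 and O7 must still be differentiated and the sulfinyl group exchanged for methyl, which makes the sequence several steps longer.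
- In comparison, the chosen route forms ring A after the stereocentre is in place, under neutral conditions, and is shorter.

Alternative 3: Ring C would be cut at C4a–C4, C4–C3 and O1–C2. In the forward direction the iodophenol 3,5-bis(benzyloxy)-2-iodo-4-[(2S)-1-methylpiperidin-2-yl]phenol A9, carbon monoxide A11 and phenylacetylene A10 would be joined by a palladium-catalysed carbonylative coupling in a secondary amine. An aroylpalladium species would give an alkynone, which cyclises to 5,7-bis(benzyloxy)-6-[(2S)-1-methylpiperidin-2-yl]flavone A8.
- For: three bonds and ring C form in one operation of a known class, on a symmetric ring A that already carries the N-methylamine. That ring closure is better precedented than the chosen one.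
- Against: the plan does not address C2′, so A9 needs its own asymmetric synthesis of a 2-arylpiperidine on a fully substituted arene. The iodide of A9 is crowded, and the alkynone can close in a five-membered (aurone) mode. A8 still requires selective 5-O-debenzylation with a Lewis acid next to the labile benzylic amine, followed by methylation and a final debenzylation.
- In comparison, the chosen route handles regiochemistry, stereocentre and ring A in one line of steps, and accepts in exchange a key step without direct precedent.

Key step: step 8

## Route

Assumption: the target is taken as the free base with (S) configuration at C2′ as drawn, and acid 8 is treated as a commercial compound. Primed locants refer to the piperidine.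

Step 1
Reactants: 1 benzoylacetone (1-phenylbutane-1,3-dione); 2 ethyl acetate
Product: 4 1-phenylhexane-1,3,5-trione, via dilithium dienediolate 3 (not isolated)
Conditions: 1 (2.0 equiv), LiN(iPr)2 (4.0 equiv), THF, 0 °C; 2 (1.0 equiv), 0 °C → rt; aq. HCl
Reagents that add atoms: none
Why: Claisen-type acylation of a 1,3-diketone dianion, which reacts at its terminal, least stabilised carbon; the second equivalent of 3 absorbs the acidic triketone and the excess of 1 is recovered.

Step 2
Reactants: 4 1-phenylhexane-1,3,5-trione
Product: 5 2-methyl-6-phenyl-4H-pyran-4-one
Conditions: conc. H2SO4, 0 °C → rt; ice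
Reagents that add atoms: none
Why: Acid-catalysed cyclodehydration of a 1,3,5-triketone; the enol oxygen of one terminal carbonyl adds to the other and water is lost, and only one 4-pyranone is possible.

Step 3
Reactants: 5 2-methyl-6-phenyl-4H-pyran-4-one
Product: 7 (4-oxo-6-phenyl-4H-pyran-2-yl)acetic acid, via lithium dienolate 6 (not isolated)
Conditions: LiN(SiMe3)2 (1.1 equiv), THF, −78 °C; CO2 (dry gas), −78 → −20 °C; cold 1 M HCl to pH 2–3, extraction and concentration below 20 °C
Reagents that add atoms: carbon dioxide, O=C=O
Why: Lateral metalation of the 2-methyl group, which is vinylogously activated by C4=O, followed by carboxylation of the extended enolate at its terminal carbon; the hindered amide base avoids addition to the ring, and the acid is kept cold and used at once because it is a vinylogous β-keto acid.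

Step 4
Reactants: 8 (2S)-1-(benzyloxycarbonyl)piperidine-2-carboxylic acid
Product: 10 benzyl (2S)-2-(2-diazoacetyl)piperidine-1-carboxylate, via isobutyl carbonic mixed anhydride 9 (not isolated)
Conditions: i-BuOCOCl, N-methylmorpholine, THF, −15 °C; CH2N2, Et2O, 0 °C → rt
Reagents that add atoms: diazomethane, C=[N+]=[N-]
Why: Acylation of diazomethane by a mixed anhydride, the first half of an Arndt–Eistert homologation; the urethane nitrogen cannot form an oxazolone, so C2′ should keep its configuration.

Step 5
Reactants: 10 benzyl (2S)-2-(2-diazoacetyl)piperidine-1-carboxylate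
Product: 12 tert-butyl 2-[(2S)-1-(benzyloxycarbonyl)piperidin-2-yl]acetate, via ketene 11 (not isolated)
Conditions: PhCO2Ag (0.1 equiv), Et3N (3 equiv), t-BuOH–THF, 50 °C, dark
Reagents that add atoms: tert-butanol, CC(C)(C)O
Why: Wolff rearrangement; C2′ migrates to the carbene carbon with retention and the ketene is captured by the alcohol, giving the homologous tert-butyl ester with the (S) centre intact.

Step 6
Reactants: 12 tert-butyl 2-[(2S)-1-(benzyloxycarbonyl)piperidin-2-yl]acetate
Product: 14 3-tert-butoxy-2-[(2S)-1-(benzyloxycarbonyl)piperidin-2-yl]-3-oxopropanoic acid (both epimers at the malonate carbon), via lithium ester enolate 13 (not isolated)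
Conditions: LiN(iPr)2 (1.1 equiv), THF, −78 °C; CO2 (dry gas), −78 → −30 °C; cold 1 M HCl to pH 3
Reagents that add atoms: carbon dioxide, O=C=O
Why: Carboxylation of a kinetic ester enolate to a malonic half ester; at −78 °C expulsion of the β-carbamate nitrogen should not compete, and the new malonate centre is of no consequence because it becomes sp2 in the ketene.

Step 7
Reactants: 7 (4-oxo-6-phenyl-4H-pyran-2-yl)acetic acid; 14 3-tert-butoxy-2-[(2S)-1-(benzyloxycarbonyl)piperidin-2-yl]-3-oxopropanoic acid
Product: 17 tert-butyl 2-[(2S)-1-(benzyloxycarbonyl)piperidin-2-yl]-3-oxo-4-(4-oxo-6-phenyl-4H-pyran-2-yl)butanoate (epimer mixture at C2), via acyl imidazolide 15 (not isolated), via acylmalonic half ester 16 (not isolated)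
Conditions: 7, CDI (1.05 equiv), THF, 0 °C → rt; magnesium salt of 14 (1.3 equiv; from 14 and Mg(OEt)2 (0.65 equiv), THF, rt, evaporated), THF, rt → 35 °C; cold 1 M HCl
Reagents that add atoms: none
Why: Decarboxylative Claisen condensation of a magnesium malonic half ester with an acyl imidazole (Masamune-type); the chelated malonate is a carbon nucleophile too weakly basic to deprotonate the acidic methylene of 15, and loss of CO2 from 16 makes the acylation irreversible, with C2′ not involved.

Step 8
Reactants: 17 tert-butyl 2-[(2S)-1-(benzyloxycarbonyl)piperidin-2-yl]-3-oxo-4-(4-oxo-6-phenyl-4H-pyran-2-yl)butanoate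
Product: 20 benzyl (2S)-2-(5,7-dihydroxy-4-oxo-2-phenyl-4H-chromen-6-yl)piperidine-1-carboxylate, via acylketene 18 (not isolated), via cyclohexadienone 19 (not isolated)
Conditions: o-xylene, 140 °C, 17 added by syringe pump (final 0.005 M), dry N2 sweep to carry off t-BuOH
Reagents that add atoms: none
Why: Proposed new method: heating the enol form of 17 should expel tert-butanol through a six-centre transition state to give acylketene 18, the thermal behaviour known for tert-butyl β-keto esters (slower when α-branched, hence 140 °C). Tautomerisation of the C7 carbonyl toward the doubly activated C8 methylene then aligns C5=C6, C7=C8 and the pyranone C8a=C4a bond as a dienylketene, whose disrotatory six-electron electrocyclisation (equally an attack of the nucleophilic pyranone carbon C4a, the β-carbon of the ring enol ether, on the ketene carbon) forms C4a–C5 and closes the six-membered ring A as cyclohexadienone 19. A proton shift from C4a to the C5 oxygen gives the aromatic, chelated 5-hydroxy compound 20, which makes the closure irreversible. The closest known reactions are acylketene generation from tert-butyl β-keto esters or dioxinones, the electrocyclic closure of dienylketenes to phenols that ends cyclobutenone-based benzannulations, and the Claisen-type folding of polyketo esters to acylated 1,3,5-trihydroxybenzenes; their combination on a pyranone-masked chain is new. No stereocentre is created: the transient C4a centre of 19 vanishes on aromatisation, and C2′ is a carbamate-bearing sp3 carbon outside the reacting π system under neutral conditions, so it should be retained. The selectivity needed is carbon closure at C4a in competition with the ring oxygen O1 (also six atoms from C5, but a non-nucleophilic vinylogous ester oxygen whose acylation could only revert), with the carbamate carbonyl (a reversible, unproductive adduct) and with bimolecular trapping or dimerisation of 18. High dilution, slow addition, exclusion of water and removal of tert-butanol are meant to leave the unimolecular closure as the only irreversible exit.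

Step 9
Reactants: 20 benzyl (2S)-2-(5,7-dihydroxy-4-oxo-2-phenyl-4H-chromen-6-yl)piperidine-1-carboxylate
Product: 21 benzyl (2S)-2-[7-(benzyloxy)-5-hydroxy-4-oxo-2-phenyl-4H-chromen-6-yl]piperidine-1-carboxylate
Conditions: BnBr (1.05 equiv), K2CO3 (1.1 equiv), acetone, rt → 40 °C
Reagents that add atoms: benzyl bromide, BrCc1ccccc1
Why: Williamson etherification; the 7-OH is the more acidic phenol (vinylogous acid through C4=O) while the 5-OH is held in a hydrogen bond to C4=O, so one equivalent of halide should react at O7 only.

Step 10
Reactants: 21 benzyl (2S)-2-[7-(benzyloxy)-5-hydroxy-4-oxo-2-phenyl-4H-chromen-6-yl]piperidine-1-carboxylate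
Product: 22 benzyl (2S)-2-[7-(benzyloxy)-5-methoxy-4-oxo-2-phenyl-4H-chromen-6-yl]piperidine-1-carboxylate
Conditions: MeI (5 equiv), K2CO3 (3 equiv), DMF, 45 °C
Reagents that add atoms: iodomethane, CI
Why: Williamson methylation of the chelated 5-phenol under more forcing, polar aprotic conditions; the carbamate is tertiary, has no N–H and should resist attack by the neighbouring phenoxide at this temperature.

Step 11
Reactants: 22 benzyl (2S)-2-[7-(benzyloxy)-5-methoxy-4-oxo-2-phenyl-4H-chromen-6-yl]piperidine-1-carboxylate
Product: 25 7-hydroxy-5-methoxy-6-[(2S)-1-methylpiperidin-2-yl]-2-phenyl-4H-chromen-4-one (the target), via secondary amine 23 (not isolated), via N-hydroxymethyl amine 24 (not isolated)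
Conditions: H2 (1 atm), Pd/C (10 %), aq. CH2O (37 %, 3 equiv), MeOH–EtOAc, rt
Reagents that add atoms: formaldehyde, C=O
Why: Hydrogenolysis of the benzyl carbamate and the benzyl ether gives 23, which condenses with formaldehyde to 24 and is reduced through its iminium ion to the N-methyl amine (reductive amination); the conditions are neutral and at room temperature, so C2′ should be untouched.

## Compound list

1 | benzoylacetone (1-phenylbutane-1,3-dione) | CC(=O)CC(=O)c1ccccc1 | starting material
2 | ethyl acetate | CCOC(C)=O | starting material
3 | dilithium 1-phenylbuta-1,3-diene-1,3-diolate (dianion of 1) | [Li]OC(=C)C=C(O[Li])c1ccccc1 | intermediate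
4 | 1-phenylhexane-1,3,5-trione | CC(=O)CC(=O)CC(=O)c1ccccc1 | intermediate
5 | 2-methyl-6-phenyl-4H-pyran-4-one | Cc1cc(=O)cc(-c2ccccc2)o1 | intermediate
6 | lithium 2-methylidene-6-phenyl-2H-pyran-4-olate | C=C1C=C(O[Li])C=C(c2ccccc2)O1 | intermediate
7 | (4-oxo-6-phenyl-4H-pyran-2-yl)acetic acid | OC(=O)Cc1cc(=O)cc(-c2ccccc2)o1 | intermediate
8 | (2S)-1-(benzyloxycarbonyl)piperidine-2-carboxylic acid | OC(=O)[C@@H]1CCCCN1C(=O)OCc1ccccc1 | starting material
9 | (2S)-1-(benzyloxycarbonyl)piperidine-2-carboxylic isobutyl carbonic anhydride | CC(C)COC(=O)OC(=O)[C@@H]1CCCCN1C(=O)OCc1ccccc1 | intermediate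
10 | benzyl (2S)-2-(2-diazoacetyl)piperidine-1-carboxylate | [N-]=[N+]=CC(=O)[C@@H]1CCCCN1C(=O)OCc1ccccc1 | intermediate
11 | benzyl (2S)-2-(2-oxoethenyl)piperidine-1-carboxylate | O=C=C[C@@H]1CCCCN1C(=O)OCc1ccccc1 | intermediate
12 | tert-butyl 2-[(2S)-1-(benzyloxycarbonyl)piperidin-2-yl]acetate | CC(C)(C)OC(=O)C[C@@H]1CCCCN1C(=O)OCc1ccccc1 | intermediate
13 | lithium 1-tert-butoxy-2-[(2S)-1-(benzyloxycarbonyl)piperidin-2-yl]ethen-1-olate | CC(C)(C)OC(O[Li])=C[C@@H]1CCCCN1C(=O)OCc1ccccc1 | intermediate
14 | 3-tert-butoxy-2-[(2S)-1-(benzyloxycarbonyl)piperidin-2-yl]-3-oxopropanoic acid (epimer mixture at C2) | CC(C)(C)OC(=O)C(C(O)=O)[C@@H]1CCCCN1C(=O)OCc1ccccc1 | intermediate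
15 | 2-[2-(imidazol-1-yl)-2-oxoethyl]-6-phenyl-4H-pyran-4-one | O=C(Cc1cc(=O)cc(-c2ccccc2)o1)n1ccnc1 | intermediate
16 | 2-(tert-butoxycarbonyl)-2-[(2S)-1-(benzyloxycarbonyl)piperidin-2-yl]-3-oxo-4-(4-oxo-6-phenyl-4H-pyran-2-yl)butanoic acid | CC(C)(C)OC(=O)C(C(O)=O)(C(=O)Cc1cc(=O)cc(-c2ccccc2)o1)[C@@H]1CCCCN1C(=O)OCc1ccccc1 | intermediate
17 | tert-butyl 2-[(2S)-1-(benzyloxycarbonyl)piperidin-2-yl]-3-oxo-4-(4-oxo-6-phenyl-4H-pyran-2-yl)butanoate (epimer mixture at C2) | CC(C)(C)OC(=O)C([C@@H]1CCCCN1C(=O)OCc1ccccc1)C(=O)Cc1cc(=O)cc(-c2ccccc2)o1 | intermediate
18 | benzyl (2S)-2-[1,3-dioxo-4-(4-oxo-6-phenyl-4H-pyran-2-yl)but-1-en-2-yl]piperidine-1-carboxylate (acylketene) | O=C=C([C@@H]1CCCCN1C(=O)OCc1ccccc1)C(=O)Cc1cc(=O)cc(-c2ccccc2)o1 | intermediate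
19 | benzyl (2S)-2-(7-hydroxy-4,5-dioxo-2-phenyl-4a,5-dihydro-4H-chromen-6-yl)piperidine-1-carboxylate (C4a unspecified) | O=C1C([C@@H]2CCCCN2C(=O)OCc3ccccc3)=C(O)C=C4OC(c5ccccc5)=CC(=O)C14 | intermediate
20 | benzyl (2S)-2-(5,7-dihydroxy-4-oxo-2-phenyl-4H-chromen-6-yl)piperidine-1-carboxylate | Oc1c([C@@H]2CCCCN2C(=O)OCc3ccccc3)c(O)cc4oc(-c5ccccc5)cc(=O)c14 | intermediate
21 | benzyl (2S)-2-[7-(benzyloxy)-5-hydroxy-4-oxo-2-phenyl-4H-chromen-6-yl]piperidine-1-carboxylate | Oc1c([C@@H]2CCCCN2C(=O)OCc3ccccc3)c(OCc6ccccc6)cc4oc(-c5ccccc5)cc(=O)c14 | intermediate
22 | benzyl (2S)-2-[7-(benzyloxy)-5-methoxy-4-oxo-2-phenyl-4H-chromen-6-yl]piperidine-1-carboxylate | COc1c([C@@H]2CCCCN2C(=O)OCc3ccccc3)c(OCc6ccccc6)cc4oc(-c5ccccc5)cc(=O)c14 | intermediate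
23 | 7-hydroxy-5-methoxy-2-phenyl-6-[(2S)-piperidin-2-yl]-4H-chromen-4-one | COc1c([C@@H]2CCCCN2)c(O)cc3oc(-c4ccccc4)cc(=O)c13 | intermediate
24 | 7-hydroxy-6-[(2S)-1-(hydroxymethyl)piperidin-2-yl]-5-methoxy-2-phenyl-4H-chromen-4-one | COc1c([C@@H]2CCCCN2CO)c(O)cc3oc(-c4ccccc4)cc(=O)c13 | intermediate
25 | 7-hydroxy-5-methoxy-6-[(2S)-1-methylpiperidin-2-yl]-2-phenyl-4H-chromen-4-one | COc1c([C@@H]2CCCCN2C)c(O)cc2oc(-c3ccccc3)cc(=O)c12 | target

## Step count and least certain steps

Total: 11 steps. Longest linear sequence: 8 steps (steps 4–11 from 8, or equally steps 1–3 and 7–11 from 1).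

**Step 8 (key step).** Ketene generation from the α-branched ester may be slow, so that forcing temperature is needed. At that temperature the ester may instead lose isobutene and then carbon dioxide, which removes C5. The acylketene may also be diverted before it cyclises: by dimerisation, by capture by the phenolic product, or by traces of water followed by decarboxylation. Enolisation of C7 toward C8 may be too slow, and prolonged heating could erode the configuration at C2′. The fallback closes the same C4a–C5 bond ionically with known chemistry. It sets out from 17, which is warmed with 1,8-diazabicyclo[5.4.0]undec-7-ene (3 equiv) in acetonitrile at 60–80 °C. Deprotonation at C8 gives a vinylogous enolate with charge at C4a, which attacks the ester carbonyl in a Dieckmann-type intramolecular Claisen condensation, the base-mediated folding known for polyketo esters. tert-Butoxide leaves and tautomerisation gives the arene. The amidine base is not nucleophilic, so the pyranone stays closed and the regiochemistry stays defined. The stabilised C6 enolate is a poor donor for expelling the carbamate nitrogen, so C2′ should hold. The fallback comes back to the route at 20.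

**Step 7.** C-acylation of the hindered magnesium malonate, which must form a quaternary carbon next to C2′, may be sluggish. That would leave time for self-condensation of 15 through its acidic methylene or for premature decarboxylation of 14. The fallback is a kinetic crossed Claisen condensation. It sets out from 12, which is converted to enolate 13 with LiN(iPr)2 and used in threefold excess at −78 °C against imidazolide 15 (made from 7 as in step 7). The excess enolate serves as sacrificial base, and deprotonated 15 can still reach the product by losing imidazolide to a ketene that the enolate captures at carbon. It comes back at 17.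

**Step 6.** The carbamate nitrogen may be expelled from enolate 13 (ring opening and loss of C2′), or the half ester may decarboxylate during acidic isolation. The fallback installs the carboxyl group through the rearrangement itself and avoids that enolate. It sets out from 8, which with CDI gives benzyl (2S)-2-(1H-imidazole-1-carbonyl)piperidine-1-carboxylate F1. The lithium enolate of tert-butyl acetate at −78 °C converts this into tert-butyl 3-[(2S)-1-(benzyloxycarbonyl)piperidin-2-yl]-3-oxopropanoate F2. Diazo transfer with 4-acetamidobenzenesulfonyl azide and Et3N then gives tert-butyl 2-diazo-3-[(2S)-1-(benzyloxycarbonyl)piperidin-2-yl]-3-oxopropanoate F3. Photolysis in wet THF induces a Wolff rearrangement in which C2′ migrates with retention to give tert-butyl 2-[(2S)-1-(benzyloxycarbonyl)piperidin-2-yl]-3-oxoprop-2-enoate F4, and water converts this ketene into the half ester. It comes back at 14.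

**Step 3.** The vinylogous β-keto acid may lose carbon dioxide during acidification or concentration, and the amide base may add to the pyranone instead of metalating the methyl group. The fallback never liberates the acid. It sets out from 5, which is metalated to 6 (2 equiv) and treated with CDI (1 equiv) at −78 °C. C-acylation gives the acyl imidazole directly, and the second equivalent of 6 deprotonates it and so protects it from a second addition. After neutralisation with one equivalent of acetic acid the solution is used in step 7. It comes back at 15.

**Step 11.** Formaldehyde may condense at C8 of the liberated phenol (Mannich-type substitution), the C2=C3 bond may be over-reduced, or the benzylic C2′–N bond may undergo hydrogenolysis. The fallback keeps O7 masked while nitrogen is methylated. It sets out from 20, which with chloromethyl methyl ether and iPr2NEt gives benzyl (2S)-2-[5-hydroxy-7-(methoxymethoxy)-4-oxo-2-phenyl-4H-chromen-6-yl]piperidine-1-carboxylate F5. Methylation as in step 10 gives benzyl (2S)-2-[5-methoxy-7-(methoxymethoxy)-4-oxo-2-phenyl-4H-chromen-6-yl]piperidine-1-carboxylate F6. Hydrogenolysis over Pd/C with formaldehyde then gives 5-methoxy-7-(methoxymethoxy)-6-[(2S)-1-methylpiperidin-2-yl]-2-phenyl-4H-chromen-4-one F7 with no free phenol present. Dilute HCl in methanol at room temperature finally removes the acetal. It comes back at 25.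

## Further compounds

F0 | step 8 | none | none
F0 | step 7 | none | none
F1 | step 6 | benzyl (2S)-2-(1H-imidazole-1-carbonyl)piperidine-1-carboxylate | O=C([C@@H]1CCCCN1C(=O)OCc1ccccc1)n1ccnc1
F2 | step 6 | tert-butyl 3-[(2S)-1-(benzyloxycarbonyl)piperidin-2-yl]-3-oxopropanoate | CC(C)(C)OC(=O)CC(=O)[C@@H]1CCCCN1C(=O)OCc1ccccc1
F3 | step 6 | tert-butyl 2-diazo-3-[(2S)-1-(benzyloxycarbonyl)piperidin-2-yl]-3-oxopropanoate | CC(C)(C)OC(=O)C(=[N+]=[N-])C(=O)[C@@H]1CCCCN1C(=O)OCc1ccccc1
F4 | step 6 | tert-butyl 2-[(2S)-1-(benzyloxycarbonyl)piperidin-2-yl]-3-oxoprop-2-enoate | CC(C)(C)OC(=O)C(=C=O)[C@@H]1CCCCN1C(=O)OCc1ccccc1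
F0 | step 3 | none | none
F5 | step 11 | benzyl (2S)-2-[5-hydroxy-7-(methoxymethoxy)-4-oxo-2-phenyl-4H-chromen-6-yl]piperidine-1-carboxylate | Oc1c([C@@H]2CCCCN2C(=O)OCc3ccccc3)c(OCOC)cc4oc(-c5ccccc5)cc(=O)c14
F6 | step 11 | benzyl (2S)-2-[5-methoxy-7-(methoxymethoxy)-4-oxo-2-phenyl-4H-chromen-6-yl]piperidine-1-carboxylate | COc1c([C@@H]2CCCCN2C(=O)OCc3ccccc3)c(OCOC)cc4oc(-c5ccccc5)cc(=O)c14
F7 | step 11 | 5-methoxy-7-(methoxymethoxy)-6-[(2S)-1-methylpiperidin-2-yl]-2-phenyl-4H-chromen-4-one | COc1c([C@@H]2CCCCN2C)c(OCOC)cc3oc(-c4ccccc4)cc(=O)c13
A1 | alternative 1 | 6-[(1S)-1-[but-3-enyl(methyl)amino]prop-2-enyl]-7-hydroxy-5-methoxyflavone | COc1c([C@H](C=C)N(C)CCC=C)c(O)cc2oc(-c3ccccc3)cc(=O)c12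
A2 | alternative 1 | 6-formyl-7-hydroxy-5-methoxyflavone | COc1c(C=O)c(O)cc2oc(-c3ccccc3)cc(=O)c12
A3 | alternative 1 | N-methylbut-3-en-1-amine | CNCCC=C
A4 | alternative 1 | vinylboronic acid | C=CB(O)O
A5 | alternative 2 | (2S)-2-[2,6-bis(benzyloxy)-4-(triisopropylsilyloxy)phenyl]-1-[(R)-tert-butanesulfinyl]piperidine | CC(C)(C)[S@@](=O)N1CCCC[C@H]1c2c(OCc3ccccc3)cc(O[Si](C(C)C)(C(C)C)C(C)C)cc2OCc4ccccc4
A6 | alternative 2 | (R)-N-[2,6-bis(benzyloxy)-4-(triisopropylsilyloxy)benzylidene]-2-methylpropane-2-sulfinamide | CC(C)(C)[S@@](=O)N=Cc1c(OCc2ccccc2)cc(O[Si](C(C)C)(C(C)C)C(C)C)cc1OCc3ccccc3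
A7 | alternative 2 | 4-chlorobutylmagnesium bromide | ClCCCC[Mg]Br
A8 | alternative 3 | 5,7-bis(benzyloxy)-6-[(2S)-1-methylpiperidin-2-yl]flavone | O=c1cc(-c2ccccc2)oc2cc(OCc3ccccc3)c([C@@H]4CCCCN4C)c(OCc5ccccc5)c12
A9 | alternative 3 | 3,5-bis(benzyloxy)-2-iodo-4-[(2S)-1-methylpiperidin-2-yl]phenol | Oc1cc(OCc2ccccc2)c([C@@H]3CCCCN3C)c(OCc4ccccc4)c1I
A10 | alternative 3 | phenylacetylene | C#Cc1ccccc1
A11 | alternative 3 | carbon monoxide | [C-]#[O+]
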